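(The data stem from a simulated flask for substances that don't exist, noise included.)

- Pairing substrate with partner is slow: in the grey run, with 33 mM of partner, substrate still stood at 17.8% after 15.0 min.

common to all: substrate 0.010 M
- amber: partner 9.1 mM; run made earlier
- teal: partner 17 mM; run made earlier
- grey: partner 33 mM; run made earlier
- ash: partner 10.0 mM; time 2.0 h
- cedar: partner 15.0 mM; time 2.0 h
- alder: partner 30.0 mM; time 2.0 h

| run | time / min | single product / % | substrate / % |
|---|---|---|---|
| amber | 8.00 | 22.2 | 76.8 |
| amber | 20.0 | 41.5 | 58.7 |
| amber | 40.0 | 57.4 | 41.7 |
| amber | 60.0 | 66.9 | 33.6 |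
| amber | 80.0 | 70.8 | 28.0 |
| teal | 15.0 | 56.3 | 43.3 |
| teal | 30.0 | 76.6 | 23.6 |
| teal | 50.0 | 88.3 | 11.2 |
| teal | 60.0 | 90.7 | 8.6 |
| teal | 80.0 | 94.5 | 3.6 |
| grey | 15.0 | 81.6 | 17.8 |
| grey | 30.0 | 94.6 | 4.3 |
| grey | 50.0 | 99.1 | 0.6 |
| grey | 60.0 | 99.4 | 1.1 |
| grey | 80.0 | 98.7 | 0.2 |

(scatter of a reading: 0.5 percentage points)

1. single product at the end, in percent of the substrate charged, for each flask in turn (ash, cedar, alder)

- a reading or a percentage of single product counts all its forms, free or not

- Keep a ledger for the substrate charged, which is the limiting reagent in cedar, where the partner charge is 15.0 mM against 10 mM, and in alder. In ash the two charges are equal at 10.0 mM.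
- In the grey run at 50.0 min, substrate and single product add to 99.7%, so I open two entries: substrate left and single product made.
- The grey substrate reading at 15.0 min gives 4.17 /M/min for the pairing constant, the rate of substrate loss divided by c(substrate) times c(partner). The teal run at 30.0 min reads 4.03 /M/min.
- In ash, with equal charges, the substrate entry after 2.0 h is 16.6%, so my single product entry is 83.4%.
- In cedar, the excess of partner brings the substrate entry to 2.88%, which makes single product 97.1%.
- In alder, the substrate entry is 0.00298%, and single product is >99.9%.
- The forecast gives 83.1%, 97% and 100%, close to my entries but not the same numbers. Among its grounds stands “I see no sign of reversibility or product inhibition”.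
- The flasks give 82.7% in ash, 96.4% in cedar and 98.3% in alder, with crystals counted in the single product.

    partner + single product → double product (k = 0.190 /M/min)
    crystals ⇌ single product, rate k2*(cs2 - [single product]) while solid is left; crystals form when [single product] > cs2 (solubility = 0.320 mM, k = 2.90 /min)
    substrate + partner → single product (k = 4.10 /M/min)

- In alder, the books close with a third entry: substrate stands at 0%, and double product takes 1.66%.
- In ash at 2.00 h, the pairing constant's 16.6% of substrate stands against 17.0% in the flask.
- In alder at 1.00 h, the same constant gives 0.447% of substrate, and the flask holds 0.494%.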